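The spiro cyclohexane (ring B: spiro carbon, its two CH2 neighbours, the two ring-fusion CH and the methyl carbinol carbon) is disconnected to an eight-membered allyl aryl ether. In it the 4-oxygen of phloroacetophenone is tethered through a 2-substituted allyl unit and a limonene-derived trans-cyclopentanol back to the ortho carbon. A dearomative aromatic Claisen rearrangement contracts this oxocine by two atoms and creates the quaternary spiro carbon. It exploits the phloroglucinol character of ring A (spiro carbon between two enolisable carbonyls) and the 1,3-relation of spiro carbon and carbinol carbon in ring B. The tether fixes which carbonyl lies axial. Radical hydration and gem-diprenylation finish the route.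

Key step: step 7

Remark: commercial (+)-limonene 1,2-oxide is a cis/trans mixture at the epoxide, both isomers converging in step 2, and the enolised β-triketones 12–17 are drawn in the tautomer of the target structure.

Step 1
Reactants: 1 (+)-limonene 1,2-oxide [(4R)-1-methyl-4-(prop-1-en-2-yl)-7-oxabicyclo[4.1.0]heptane]
Product: 2 (4R)-4-(3-chloroprop-1-en-2-yl)-1-methyl-7-oxabicyclo[4.1.0]heptane
Conditions: Ca(OCl)2, CO2 (s), CH2Cl2/H2O, 0 °C
Reagents that add atoms: calcium hypochlorite, [Ca+2].[O-]Cl.[O-]Cl
Why: Ene-type allylic chlorination by hypochlorous acid made in situ should attack the only alkene (the 1,1-disubstituted one) with transposition of the double bond; no stereocentre is formed, C4 is untouched, and any epoxide hydrolysed here converges in step 2.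

Step 2
Reactants: 2 (4R)-4-(3-chloroprop-1-en-2-yl)-1-methyl-7-oxabicyclo[4.1.0]heptane
Product: 4 (3R)-3-(3-chloroprop-1-en-2-yl)-6-oxoheptanal, via diol 3 (not isolated)
Conditions: H5IO6, THF/H2O, 0 °C to rt
Reagents that add atoms: water, O
Why: Acid-catalysed epoxide hydrolysis to diol 3 followed in the same flask by periodate glycol cleavage (Malaprade reaction) should give the keto aldehyde from both epoxide diastereomers, the allylic chloride and the stereocentre being unaffected.

Step 3
Reactants: 4 (3R)-3-(3-chloroprop-1-en-2-yl)-6-oxoheptanal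
Product: 5 (1S,2R,5R)-5-(3-chloroprop-1-en-2-yl)-2-hydroxy-2-methylcyclopentane-1-carbaldehyde
Conditions: L-proline (30 mol %), DMSO, rt
Reagents that add atoms: none
Why: Proline-catalysed 5-enolexo intramolecular aldol addition (aldehyde enamine onto the methyl ketone, stopping at the tertiary aldol as in the Hajos–Parrish reaction) should place the formyl group trans to the neighbouring side chain (also the thermodynamic position, reachable by enamine epimerisation) and the hydroxyl cis to the formyl group through the carboxylic-acid-bridged transition state, L-proline being expected to be the matched catalyst because it delivers the (S) α-carbon.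

Step 4
Reactants: 5 (1S,2R,5R)-5-(3-chloroprop-1-en-2-yl)-2-hydroxy-2-methylcyclopentane-1-carbaldehyde
Product: 6 (1R,2S,3R)-3-(3-chloroprop-1-en-2-yl)-2-(dimethoxymethyl)-1-methylcyclopentan-1-ol
Conditions: CH(OMe)3, MeOH, PPTS (cat.), rt
Reagents that add atoms: methanol, CO; trimethyl orthoformate, COC(OC)OC
Why: Acid-catalysed acetalisation with orthoformate as water scavenger masks the β-hydroxy aldehyde against retro-aldol cleavage and elimination in the basic next step, leaving the stereocentres unchanged.

Step 5
Reactants: 6 (1R,2S,3R)-3-(3-chloroprop-1-en-2-yl)-2-(dimethoxymethyl)-1-methylcyclopentan-1-ol; 7 1-(2,4,6-trihydroxyphenyl)ethan-1-one (phloroacetophenone)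
Product: 8 1-[4-({2-[(1R,2S,3R)-2-(dimethoxymethyl)-3-hydroxy-3-methylcyclopentyl]prop-2-en-1-yl}oxy)-2,6-dihydroxyphenyl]ethan-1-one
Conditions: K2CO3, KI (cat.), acetone, reflux (7 in slight excess)
Reagents that add atoms: none
Why: Williamson ether synthesis: the 4-hydroxyl is the most acidic and the only one not hydrogen-bonded to the acetyl group, so K2CO3 in acetone should O-alkylate it selectively with the primary allylic chloride, iodide catalysis speeding the displacement.

Step 6
Reactants: 8 1-[4-({2-[(1R,2S,3R)-2-(dimethoxymethyl)-3-hydroxy-3-methylcyclopentyl]prop-2-en-1-yl}oxy)-2,6-dihydroxyphenyl]ethan-1-one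
Product: 11 eight-membered allyl aryl ether (acetyl-dihydroxybenzene fused to a 3-methylideneoxocane that is trans-fused to the (R)-1-hydroxy-1-methylcyclopentane; configuration as in 5), via aldehyde 9 (not isolated), via ortho-quinone methide 10 (not isolated)
Conditions: PPTS, acetone/H2O, 40 °C; then L-proline (30 mol %), Hantzsch ester, CH2Cl2/EtOH (2 mM), rt
Reagents that add atoms: none
Why: Mild acid hydrolysis unmasks aldehyde 9, which should condense with the ring carbon ortho to the ether oxygen to ortho-quinone methide 10 that Hantzsch ester reduces (organocatalytic reductive alkylation: Knoevenagel condensation then transfer hydrogenation), high dilution favouring the eight-membered ring; no new stereocentre is formed and the former formyl-bearing carbon keeps its thermodynamic trans arrangement.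

Step 7
Reactants: 11 eight-membered allyl aryl ether
Product: 12 (1R,3'R,3a'S,7a'R)-3-acetyl-3',4-dihydroxy-3'-methyl-7'-methylideneoctahydrospiro[cyclohex-3-ene-1,5'-indene]-2,6-dione
Conditions: PhNEt2, 150 °C (sealed tube); acidic work-up
Reagents that add atoms: none
Why: Thermal [3,3]-sigmatropic aromatic Claisen rearrangement: the terminal methylene carbon of the allyl unit bonds to the ortho carbon that already bears the cyclopentylmethyl CH2, the O–CH2 bond breaks, and the 6,6-disubstituted dienone cannot rearomatise but tautomerises to the enolised β-triketone, which should make the step irreversible. The closest known reactions are the dearomative ortho-Claisen rearrangements of acylphloroglucinol allyl ethers and Claisen ring contractions of medium-ring allyl vinyl ethers. The six-membered carbocycle closes as the eight-membered oxocine contracts by two atoms (the aryl C–O carbon, the oxygen and the OCH2 carbon leave the ring, the former =CH2 carbon enters) through a bicyclo[3.3.1]-like chair–chair transition state. The new spiro stereocentre is controlled by the tether: the carbon that carried the ether oxygen (the later C6 carbonyl, next to the future diprenyl carbon) must lie over the central allyl carbon, that is axial on the nascent chair, and this chair is locked by the trans-fused cyclopentane with its ring-fusion bonds equatorial. The step needs regioselectivity for the substituted ortho carbon over the free one, which the three-atom tether secures because the free ortho carbon is out of reach.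

Step 8
Reactants: 12 (1R,3'R,3a'S,7a'R)-3-acetyl-3',4-dihydroxy-3'-methyl-7'-methylideneoctahydrospiro[cyclohex-3-ene-1,5'-indene]-2,6-dione
Product: 14 (1R,3'R,3a'S,7'R,7a'R)-3-acetyl-3',4,7'-trihydroxy-3',7'-dimethyloctahydrospiro[cyclohex-3-ene-1,5'-indene]-2,6-dione, via hydroperoxide 13 (not isolated)
Conditions: Mn(dpm)3 (cat.), PhSiH3, O2 (1 atm), iPrOH/CH2Cl2, 0 °C to rt; then PPh3
Reagents that add atoms: dioxygen, O=O
Why: Mukaiyama-type hydration by metal-hydride hydrogen atom transfer to the only unactivated alkene gives the tertiary radical, which should be trapped by O2 on the equatorial face, away from the axial C6 carbonyl of the spiro ring, so that the hydroxyl ends equatorial and the methyl axial, PPh3 then reducing hydroperoxide 13.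

Step 9
Reactants: 14 (1R,3'R,3a'S,7'R,7a'R)-3-acetyl-3',4,7'-trihydroxy-3',7'-dimethyloctahydrospiro[cyclohex-3-ene-1,5'-indene]-2,6-dione; 15 1-bromo-3-methylbut-2-ene (prenyl bromide, first equivalent)
Product: 17 (1R,3'R,3a'S,7'R,7a'R)-3-acetyl-3',4,7'-trihydroxy-3',7'-dimethyl-5,5-bis(3-methylbut-2-en-1-yl)octahydrospiro[cyclohex-3-ene-1,5'-indene]-2,6-dione (CNP0266834.2), via monoprenyl trione 16 (not isolated)
Conditions: 15 (2.5 equiv in total), NaOMe (3 equiv), MeOH, 0 °C to rt; aq. HCl work-up
Reagents that add atoms: 1-bromo-3-methylbut-2-ene (prenyl bromide, second equivalent), CC(C)=CCBr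
Why: Double C-alkylation of the only remaining nucleophilic ring carbon of the enolised β-triketone under methoxide (as in lupulone-type gem-diprenylations) should proceed via monoprenyl trione 16, which is deprotonated again and takes up the second equivalent of prenyl bromide, without touching the quaternary spiro centre or the tertiary alcohols, and no stereocentre is created.

Compound list
1 | (+)-limonene 1,2-oxide, (4R)-1-methyl-4-(prop-1-en-2-yl)-7-oxabicyclo[4.1.0]heptane (cis/trans mixture) | CC12OC1C[C@@H](CC2)C(=C)C | starting material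
2 | (4R)-4-(3-chloroprop-1-en-2-yl)-1-methyl-7-oxabicyclo[4.1.0]heptane | CC12OC1C[C@@H](CC2)C(=C)CCl | intermediate
3 | (4R)-4-(3-chloroprop-1-en-2-yl)-1-methylcyclohexane-1,2-diol | CC1(O)C(O)C[C@@H](CC1)C(=C)CCl | intermediate (not isolated)
4 | (3R)-3-(3-chloroprop-1-en-2-yl)-6-oxoheptanal | O=CC[C@@H](CCC(C)=O)C(=C)CCl | intermediate
5 | (1S,2R,5R)-5-(3-chloroprop-1-en-2-yl)-2-hydroxy-2-methylcyclopentane-1-carbaldehyde | O=C[C@H]1[C@@H](CC[C@@]1(C)O)C(=C)CCl | intermediate
6 | (1R,2S,3R)-3-(3-chloroprop-1-en-2-yl)-2-(dimethoxymethyl)-1-methylcyclopentan-1-ol | COC(OC)[C@H]1[C@@H](CC[C@@]1(C)O)C(=C)CCl | intermediate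
7 | 1-(2,4,6-trihydroxyphenyl)ethan-1-one | CC(=O)c1c(O)cc(O)cc1O | starting material
8 | 1-[4-({2-[(1R,2S,3R)-2-(dimethoxymethyl)-3-hydroxy-3-methylcyclopentyl]prop-2-en-1-yl}oxy)-2,6-dihydroxyphenyl]ethan-1-one | COC(OC)[C@H]1[C@@H](CC[C@@]1(C)O)C(=C)COc1cc(O)c(C(C)=O)c(O)c1 | intermediate
9 | (1S,2R,5R)-5-[3-(4-acetyl-3,5-dihydroxyphenoxy)prop-1-en-2-yl]-2-hydroxy-2-methylcyclopentane-1-carbaldehyde | O=C[C@H]1[C@@H](CC[C@@]1(C)O)C(=C)COc1cc(O)c(C(C)=O)c(O)c1 | intermediate (not isolated)
10 | ortho-quinone methide of 11 (ring-fused alkylidene dienone, exocyclic C=CH within the eight-membered ring) | CC(=O)C=1C(=O)/C2=C/[C@H]3[C@@H](CC[C@@]3(C)O)C(=C)COC2=CC=1O | intermediate (not isolated)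
11 | eight-membered allyl aryl ether: 1-acetyl-2,6-dihydroxybenzene fused at C3/C4 to the ring ArC3–CH2–CH–CH–C(=CH2)–CH2–O–ArC4, the two CH trans-fused to a cyclopentane whose (R)-methyl carbinol carbon is next to the CH that carries the ArCH2 group | CC(=O)c1c(O)c2C[C@H]3[C@@H](CC[C@@]3(C)O)C(=C)COc2cc1O | intermediate
12 | (1R,3'R,3a'S,7a'R)-3-acetyl-3',4-dihydroxy-3'-methyl-7'-methylideneoctahydrospiro[cyclohex-3-ene-1,5'-indene]-2,6-dione | CC(=O)C1=C(O)CC(=O)[C@]2(C[C@H]3[C@@H](CC[C@@]3(C)O)C(=C)C2)C1=O | intermediate
13 | 7'-hydroperoxide of 14 | CC(=O)C1=C(O)CC(=O)[C@]2(C[C@H]3[C@@H](CC[C@@]3(C)O)[C@](C)(OO)C2)C1=O | intermediate (not isolated)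
14 | (1R,3'R,3a'S,7'R,7a'R)-3-acetyl-3',4,7'-trihydroxy-3',7'-dimethyloctahydrospiro[cyclohex-3-ene-1,5'-indene]-2,6-dione | CC(=O)C1=C(O)CC(=O)[C@]2(C[C@H]3[C@@H](CC[C@@]3(C)O)[C@](C)(O)C2)C1=O | intermediate
15 | 1-bromo-3-methylbut-2-ene | CC(C)=CCBr | starting material
16 | 5-monoprenyl derivative of 14 (dienol form) | CC(=O)C1=C(O)C(CC=C(C)C)=C(O)[C@]2(C[C@H]3[C@@H](CC[C@@]3(C)O)[C@](C)(O)C2)C1=O | intermediate (not isolated)
17 | (1R,3'R,3a'S,7'R,7a'R)-3-acetyl-3',4,7'-trihydroxy-3',7'-dimethyl-5,5-bis(3-methylbut-2-en-1-yl)octahydrospiro[cyclohex-3-ene-1,5'-indene]-2,6-dione | CC(=O)C1=C(O)C(CC=C(C)C)(CC=C(C)C)C(=O)[C@]2(C[C@H]3[C@@H](CC[C@@]3(C)O)[C@](C)(O)C2)C1=O | target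

Total step count: 9. Longest linear sequence: 9 steps (from 1).

Steps most likely to fail

Step 6. Intermolecular condensation (oligomerisation) may outrun closure of the eight-membered ring, and the amine catalyst may eliminate water from the β-hydroxy aldehyde before it condenses. The fallback closes the ring at the C–O bond instead of the C–C bond. It sets out from 5: chloride–acetate exchange (KOAc, DMF, rt) would give 2-[(1R,2S,3R)-2-formyl-3-hydroxy-3-methylcyclopentyl]prop-2-en-1-yl acetate F1. Intermolecular reductive alkylation of an excess of 7 with it (L-proline, Hantzsch ester, CH2Cl2/EtOH) would give the C-alkylated phloroacetophenone acetate F2. Methanolysis (K2CO3, MeOH) would give the allylic alcohol F3. An intramolecular Mitsunobu etherification at the most acidic 4-hydroxyl (PPh3, DIAD, THF, high dilution), which should react at oxygen and not at the ring carbon, would then return to 11.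

Step 3. The ketone face may be attacked with poor selectivity, giving the epimeric carbinol, or the aldol may dehydrate to the enal. The fallback sets the carbinol by a directed epoxidation and sets out from 4. Aldol condensation (piperidine, AcOH) would give (5R)-5-(3-chloroprop-1-en-2-yl)-2-methylcyclopent-1-ene-1-carbaldehyde F4. Luche reduction (NaBH4, CeCl3, MeOH) would give the allylic alcohol F5. Hydroxyl-directed epoxidation anti to the side chain (VO(acac)2, t-BuOOH) would give the epoxy alcohol F6, and Dess–Martin oxidation the epoxy aldehyde F7. SmI2 (THF/MeOH, −90 °C, at which the allylic chloride should survive) would cleave the Cα–O bond; equilibration of the α-carbon to the trans aldehyde returns to 5.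

Step 8. The acidic β-triketone may sequester the manganese catalyst, and oxygen may trap the tertiary radical with insufficient facial selectivity. The fallback is an ionic Markovnikov hydration and sets out from 12. Oxymercuration (Hg(OAc)2, THF/H2O), with water attacking the tertiary carbon from the equatorial side, would give the organomercurial F8. Reductive demercuration (NaBH4, aqueous NaOH, the triketone being protected as its enolate) returns to 14.

Further compounds
F1 | step 6 | 2-[(1R,2S,3R)-2-formyl-3-hydroxy-3-methylcyclopentyl]prop-2-en-1-yl acetate | O=C[C@H]1[C@@H](CC[C@@]1(C)O)C(=C)COC(C)=O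
F2 | step 6 | 2-{(1R,2S,3R)-2-[(3-acetyl-2,4,6-trihydroxyphenyl)methyl]-3-hydroxy-3-methylcyclopentyl}prop-2-en-1-yl acetate | CC(=O)c1c(O)cc(O)c(C[C@H]2[C@@H](CC[C@@]2(C)O)C(=C)COC(C)=O)c1O
F3 | step 6 | 1-(2,4,6-trihydroxy-3-{[(1S,2R,5R)-2-hydroxy-5-(3-hydroxyprop-1-en-2-yl)-2-methylcyclopentyl]methyl}phenyl)ethan-1-one | CC(=O)c1c(O)cc(O)c(C[C@H]2[C@@H](CC[C@@]2(C)O)C(=C)CO)c1O
F4 | step 3 | (5R)-5-(3-chloroprop-1-en-2-yl)-2-methylcyclopent-1-ene-1-carbaldehyde | O=CC1=C(C)CC[C@H]1C(=C)CCl
F5 | step 3 | [(5R)-5-(3-chloroprop-1-en-2-yl)-2-methylcyclopent-1-en-1-yl]methanol | OCC1=C(C)CC[C@H]1C(=C)CCl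
F6 | step 3 | [(1R,2S,5R)-2-(3-chloroprop-1-en-2-yl)-5-methyl-6-oxabicyclo[3.1.0]hexan-1-yl]methanol | OC[C@@]12O[C@]1(C)CC[C@H]2C(=C)CCl
F7 | step 3 | (1S,2S,5R)-2-(3-chloroprop-1-en-2-yl)-5-methyl-6-oxabicyclo[3.1.0]hexane-1-carbaldehyde | O=C[C@@]12O[C@]1(C)CC[C@H]2C(=C)CCl
F8 | step 8 | 7'-[(acetoxymercurio)methyl] analogue of 14 (HgOAc on the former methylene carbon, hydroxyl on C7') | CC(=O)C1=C(O)CC(=O)[C@]2(C[C@H]3[C@@H](CC[C@@]3(C)O)[C@](C[Hg]OC(C)=O)(O)C2)C1=O
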